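Count the L. I follow one flask in which L and G give J, with its own early run, beta, and an earlier run, delta, beside it.

all flasks: L 0.0605 M
- beta: G 0.055 M; temperature 50 °C; the very flask that is asked about, followed so far
- delta: G 0.037 M; temperature 35 °C; run made earlier
- flask: G 0.055 M; temperature 50 °C; time 30 min

| run | time / min | J / % |
|---|---|---|
| beta | 4.00 | 63.4 |
| beta | 8.00 | 61.8 |
| beta | 10.0 | 60.4 |
| beta | 15.0 | 65.0 |
| beta | 20.0 | 62.1 |
| delta | 3.00 | 72.2 |
| delta | 5.00 | 80.4 |
| delta | 8.00 | 79.9 |
| delta | 10.0 | 80.5 |
| delta | 12.0 | 79.8 |

(standard deviation of a reading: 1 percentage point)

- grey: change nothing and wait 10 min more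
- ochre: at 30 min raise the temperature by 10 K, then wait 10 min
- teal: at 30 min take out 90% of the J then present, then wait 10 min
- amber: at 30 min add L, 100% of the amount charged, then wait 10 min

- J, in percent of the G first charged, at 30 min
- the option that brings most further J ("none" if no option brings more than 2 percentage points) (grey / ochre / teal / amber / none)
- J present, with what was taken out counted in, in percent of the G first charged, after grey
- J present, with what was taken out counted in, in percent of the G first charged, after teal

- removed J is counted in
- the analysis behind the earlier runs scatters by 1 percentage point, standard deviation
- additions bring no volume worth counting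

I take one J to hold one G and one L. Beta lies flat at a mean of 62.5% of its G, which is 56.9% of its L. That second figure is the capture share, the part of the charged L found as J on the plateau, a selectivity measured from the even split of one half. Two rows set the runs side by side:

- beta: L per G 1.10; plateau 62.5%; capture share 56.9%
- delta: L per G 1.64; plateau 80.2%; capture share 49.0%

Reading down the first column, delta has more L per G. Its plateau is higher, yet its capture share is lower, at half, while beta stands above the even split. The temperatures differ too, so the rows don't separate the two settings. The uncaptured 43.1% of beta's L may be free and in balance with J, or gone elsewhere, and a flat line shows neither.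

My reckoning keeps 62.5% at 30 min and after grey. I reckon that a dose of L captured at 56.9% gives 63 percentage points, more than the 37.5% of G that the plateau leaves at one G per J, so in this reckoning that G is amber's ceiling. Amber pays on both readings and teal on one, so I choose amber and put no number on teal.

The forecast gives 62.5% now, amber as best, 62.5% after grey and 79% after teal, reading the plateaus as “a reversible, exothermic L + G ⇌ J”.

The flask gives 62.5% at 30 min and 62.5% after grey, and teal gives 62.5%, which is 17 points below the forecast. Amber is best, adding 25 points.

    G + L → J, rate k1*[G]^1.5*[L]^0.5 (k = 0.880 M⁻¹ s⁻¹, Ea = 43.0 kJ mol⁻¹)
    L → X (k = 0.0313 s⁻¹, Ea = 76.0 kJ mol⁻¹)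
    (constants at 50 °C)

At 30.0 min the flask holds L at 0% of its charge and X at 0.0261 M; L is the limiting reagent, the first to run out. The amber dose has a capture share of 22.6%, less than the first charge's 56.9%. The neighbour flask with 0.036 M of L gives 44.4%, a capture share of 67.8%, more than the first charge's 56.9% in the asked flask.

(All runs come from a simulation for substances that don't exist.)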